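**Retrosynthetic overview**

1. Ring C (the pyranone) is opened last at O1–C2: the flavone goes back to an open-chain 2-methoxy-1,3-diketone with free ring A hydroxyls, and before that to the same diketone with all five phenols masked as benzyl ethers.
2. Key disconnection: C4a–C4 and C4–C3 of that diketone are cut together. C4 comes from carbon monoxide, C4a from a ring A aryl iodide and C3 from the α-carbon of a ring B methoxymethyl ketone (palladium-catalysed carbonylative α-arylation).
3. Feature used: C4 is an isolated carbonyl carbon. One neighbour is C4a, the only carbon-bearing atom of the fully substituted ring A (oxygen on C5, C6, C7, C8 and C8a, mirror-symmetric about the C4a–C7 axis); the other is C3, which already carries its methoxy group.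
4. Ring A iodide: phloroglucinol → tribenzyl ether → dibromide → double methoxylation → iodination of the last C–H. Ring B ketone: 3,5-dihydroxy-4-methoxybenzoic acid → perbenzylation → crossed Claisen condensation with methyl methoxyacetate → dealkoxycarbonylation.
5. Ring order: rings A and B are bought as benzene rings; ring C is the only ring made, by cyclodehydration in the last step.

Key step: step 8

Remark: the debenzylated diketone is drawn in its open diketo form; in solution it should equilibrate with enol and cyclic hemiketal forms, all of which converge on the flavone under acid.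

**Route**

Step 1
Reactants: 1 phloroglucinol (benzene-1,3,5-triol)
Product: 2 1,3,5-tris(benzyloxy)benzene
Conditions: BnBr (3.3 equiv), K2CO3, DMF, 0 °C → rt
Reagents that add atoms: benzyl bromide, BrCc1ccccc1
Why: Williamson ether synthesis, in which carbonate in a dipolar aprotic solvent at low temperature should favour O- over C-benzylation of phloroglucinol.

Step 2
Reactants: 2 1,3,5-tris(benzyloxy)benzene
Product: 3 1,3,5-tris(benzyloxy)-2,4-dibromobenzene
Conditions: NBS (2.05 equiv), CH2Cl2, −10 °C → rt, dark
Reagents that add atoms: N-bromosuccinimide, O=C1CCC(=O)N1Br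
Why: Electrophilic aromatic bromination; the three equivalent C–H positions each lie between two alkoxy groups and each bromine introduced lowers the reactivity of what remains, so two equivalents should stop at the dibromide.

Step 3
Reactants: 3 1,3,5-tris(benzyloxy)-2,4-dibromobenzene
Product: 4 1,3,5-tris(benzyloxy)-2,4-dimethoxybenzene
Conditions: NaOMe (6 equiv), CuBr (0.4 equiv), MeOH–DMF, 110 °C
Reagents that add atoms: sodium methoxide, [Na+].[O-]C
Why: Ullmann-type copper-mediated methoxylation of aryl bromides, which tolerates ortho alkoxy groups and leaves benzyl ethers untouched.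

Step 4
Reactants: 4 1,3,5-tris(benzyloxy)-2,4-dimethoxybenzene
Product: 5 1,3,5-tris(benzyloxy)-2-iodo-4,6-dimethoxybenzene
Conditions: NIS (1.1 equiv), CF3CO2H (0.1 equiv), MeCN, 0 °C → rt, dark
Reagents that add atoms: N-iodosuccinimide, O=C1CCC(=O)N1I
Why: Electrophilic aromatic iodination at the only ring C–H left, which is ortho to two benzyloxy groups and para to the third.

Step 5
Reactants: 6 3,5-dihydroxy-4-methoxybenzoic acid
Product: 7 benzyl 3,5-bis(benzyloxy)-4-methoxybenzoate
Conditions: BnBr (3.5 equiv), K2CO3, DMF, 60 °C
Reagents that add atoms: benzyl bromide, BrCc1ccccc1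
Why: Williamson etherification of both phenols together with O-alkylation of the carboxylate, which protects ring B and turns the acid into a non-enolisable acyl donor.

Step 6
Reactants: 7 benzyl 3,5-bis(benzyloxy)-4-methoxybenzoate; 8 methyl methoxyacetate
Product: 10 methyl 3-[3,5-bis(benzyloxy)-4-methoxyphenyl]-2-methoxy-3-oxopropanoate (racemic), via lithium ester enolate 9 (not isolated)
Conditions: 8 (1.2 equiv), LiN(SiMe3)2 (2.4 equiv), THF, −78 °C; then 7, −78 °C → rt; 1 M HCl
Reagents that add atoms: none
Why: Crossed Claisen condensation, in which the preformed enolate 9 is acylated by the non-enolisable benzoate 7 and the second equivalent of base holds the β-keto ester as its enolate and so drives the equilibrium.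

Step 7
Reactants: 10 methyl 3-[3,5-bis(benzyloxy)-4-methoxyphenyl]-2-methoxy-3-oxopropanoate
Product: 12 1-[3,5-bis(benzyloxy)-4-methoxyphenyl]-2-methoxyethan-1-one, via lithium β-keto carboxylate 11 (not isolated)
Conditions: LiCl (3 equiv), H2O (2 equiv), DMSO, 140 °C
Reagents that add atoms: none
Why: Krapcho dealkoxycarbonylation, in which chloride demethylates the ester by SN2 attack and carboxylate 11 loses CO2 through the ketone enolate under neutral conditions that spare the benzyl ethers.

Step 8
Reactants: 5 1,3,5-tris(benzyloxy)-2-iodo-4,6-dimethoxybenzene; 12 1-[3,5-bis(benzyloxy)-4-methoxyphenyl]-2-methoxyethan-1-one (1.3 equiv); 13 carbon monoxide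
Product: 14 3-[3,5-bis(benzyloxy)-4-methoxyphenyl]-2-methoxy-1-[2,4,6-tris(benzyloxy)-3,5-dimethoxyphenyl]propane-1,3-dione (racemic, enolisable)
Conditions: Pd(dba)2 (5 mol%), Xantphos (6 mol%), MgCl2 (2 equiv), Et3N (3 equiv), CO (1 atm), 1,4-dioxane, 80 °C; then dilute HCl
Reagents that add atoms: none
Why: Oxidative addition of the C–I bond of 5 to zerovalent palladium gives an arylpalladium iodide (divalent palladium), CO inserts to form the aroyl complex, the magnesium enolate of 12 (soft enolisation with MgCl2/Et3N, helped by chelation through the α-methoxy oxygen) displaces iodide, and C–C reductive elimination releases 14 as its magnesium diketonate, so that C4a–C4 forms first and C4–C3 second. The closest known reaction type is the palladium-catalysed carbonylative α-arylation of aryl alkyl ketones with aryl iodides to 1,3-diketones. No ring is closed; the one new stereocentre, the methoxy-bearing carbon between the carbonyls, is enolisable, forms as the racemate and ends as the sp2 carbon C3. The step needs CO insertion to outrun direct α-arylation and C-aroylation to outrun O-aroylation: the two ortho benzyloxy groups slow enolate attack and reductive elimination at the aryl–palladium stage but leave room for the small CO ligand, and the wide-bite-angle Xantphos favours reductive elimination from the carbon-bound enolate. Ketone 12 has a single enolisable position, and the chelated magnesium diketonate of 14 is protected against a second aroylation. A CO atmosphere with an amine base and no carboxylate or carbonate also disfavours cyclopalladation of an ortho benzyloxy group.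

Step 9
Reactants: 14 3-[3,5-bis(benzyloxy)-4-methoxyphenyl]-2-methoxy-1-[2,4,6-tris(benzyloxy)-3,5-dimethoxyphenyl]propane-1,3-dione
Product: 15 1-(3,5-dihydroxy-4-methoxyphenyl)-2-methoxy-3-(2,4,6-trihydroxy-3,5-dimethoxyphenyl)propane-1,3-dione (racemic, enolisable)
Conditions: H2 (1 atm), Pd/C (10 wt% Pd), EtOAc–MeOH (1:1), rt
Reagents that add atoms: none
Why: Catalytic hydrogenolysis of the five aryl benzyl ethers, which should be faster than reduction of the aryl ketones and leaves the methyl ethers alone.

Step 10
Reactants: 15 1-(3,5-dihydroxy-4-methoxyphenyl)-2-methoxy-3-(2,4,6-trihydroxy-3,5-dimethoxyphenyl)propane-1,3-dione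
Product: 17 5,7,3',5'-tetrahydroxy-3,6,8,4'-tetramethoxyflavone (target), via cyclic hemiketal 16 (not isolated)
Conditions: H2SO4 (cat.), AcOH, 80 °C, under N2
Reagents that add atoms: none
Why: Acid-catalysed cyclodehydration as in the last stage of a Baker–Venkataraman flavone synthesis, in which an ortho hydroxyl of ring A adds to the ring B carbonyl (6-exo-trig) to give hemiketal 16 and loss of water forms the pyranone; the two ortho hydroxyls are equivalent by symmetry, so only one flavone can form.

**Compound list**

1 | phloroglucinol | Oc1cc(O)cc(O)c1 | starting material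
2 | 1,3,5-tris(benzyloxy)benzene | c1ccc(COc2cc(OCc3ccccc3)cc(OCc3ccccc3)c2)cc1 | intermediate
3 | 1,3,5-tris(benzyloxy)-2,4-dibromobenzene | Brc1c(OCc2ccccc2)cc(OCc2ccccc2)c(Br)c1OCc1ccccc1 | intermediate
4 | 1,3,5-tris(benzyloxy)-2,4-dimethoxybenzene | COc1c(OCc2ccccc2)cc(OCc2ccccc2)c(OC)c1OCc1ccccc1 | intermediate
5 | 1,3,5-tris(benzyloxy)-2-iodo-4,6-dimethoxybenzene | COc1c(OCc2ccccc2)c(I)c(OCc2ccccc2)c(OC)c1OCc1ccccc1 | intermediate
6 | 3,5-dihydroxy-4-methoxybenzoic acid | COc1c(O)cc(C(=O)O)cc1O | starting material
7 | benzyl 3,5-bis(benzyloxy)-4-methoxybenzoate | COc1c(OCc2ccccc2)cc(C(=O)OCc2ccccc2)cc1OCc1ccccc1 | intermediate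
8 | methyl methoxyacetate | COCC(=O)OC | starting material
9 | lithium (E)-1,2-dimethoxyethen-1-olate (chelated enolate of 8, α-methoxy cis to O–Li) | [Li+].CO/C=C(\[O-])OC | intermediate
10 | methyl 3-[3,5-bis(benzyloxy)-4-methoxyphenyl]-2-methoxy-3-oxopropanoate (racemic) | COC(C(=O)OC)C(=O)c1cc(OCc2ccccc2)c(OC)c(OCc2ccccc2)c1 | intermediate
11 | lithium 3-[3,5-bis(benzyloxy)-4-methoxyphenyl]-2-methoxy-3-oxopropanoate (racemic) | [Li+].COC(C(=O)[O-])C(=O)c1cc(OCc2ccccc2)c(OC)c(OCc2ccccc2)c1 | intermediate
12 | 1-[3,5-bis(benzyloxy)-4-methoxyphenyl]-2-methoxyethan-1-one | COCC(=O)c1cc(OCc2ccccc2)c(OC)c(OCc2ccccc2)c1 | intermediate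
13 | carbon monoxide | [C-]#[O+] | starting material
14 | 3-[3,5-bis(benzyloxy)-4-methoxyphenyl]-2-methoxy-1-[2,4,6-tris(benzyloxy)-3,5-dimethoxyphenyl]propane-1,3-dione (racemic, enolisable) | COC(C(=O)c1c(OCc2ccccc2)c(OC)c(OCc2ccccc2)c(OC)c1OCc1ccccc1)C(=O)c1cc(OCc2ccccc2)c(OC)c(OCc2ccccc2)c1 | intermediate
15 | 1-(3,5-dihydroxy-4-methoxyphenyl)-2-methoxy-3-(2,4,6-trihydroxy-3,5-dimethoxyphenyl)propane-1,3-dione (racemic, enolisable) | COC(C(=O)c1c(O)c(OC)c(O)c(OC)c1O)C(=O)c1cc(O)c(OC)c(O)c1 | intermediate
16 | 2-(3,5-dihydroxy-4-methoxyphenyl)-2,5,7-trihydroxy-3,6,8-trimethoxy-2,3-dihydro-4H-chromen-4-one (racemic mixture of diastereomers) | COC1C(=O)c2c(O)c(OC)c(O)c(OC)c2OC1(O)c1cc(O)c(OC)c(O)c1 | intermediate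
17 | 5,7,3',5'-tetrahydroxy-3,6,8,4'-tetramethoxyflavone (no stereocentre) | COc1c(O)cc(-c2oc3c(OC)c(O)c(OC)c(O)c3c(=O)c2OC)cc1O | target

**Step count**

Total steps: 10. Longest linear sequence: 7 steps (steps 1–4, then 8–10, from phloroglucinol); the ring B branch (steps 5–7) joins at step 8.

**Steps most likely to fail**

1. Step 8 (key step). The coupling may stall or leak into other channels. Oxidative addition and CO insertion at a carbon flanked by two benzyloxy groups may be slow, the enolate may attack before CO has inserted (direct α-arylation), or the aroyl complex may be captured at oxygen. An ortho benzyloxy group may also be cyclopalladated, or the iodide may simply be reduced. Fallback, from 5 back to 14: iodine–magnesium exchange with iPrMgCl·LiCl (THF, 0 °C) should give [2,4,6-tris(benzyloxy)-3,5-dimethoxyphenyl]magnesium chloride F1. Carboxylation with CO2 then gives 2,4,6-tris(benzyloxy)-3,5-dimethoxybenzoic acid F2, and (COCl)2 with catalytic DMF converts this into 2,4,6-tris(benzyloxy)-3,5-dimethoxybenzoyl chloride F3. C-aroylation of ketone 12 by soft enolisation (MgBr2·OEt2, iPr2NEt, CH2Cl2) returns to 14. C4 then comes from CO2 and the C4–C3 bond from a classical Claisen-type acylation, with no palladium involved.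

2. Step 3. Methoxide bound to copper can transfer a β-hydride, so that a C–Br bond is reduced instead of substituted, and the second, more crowded substitution may stop short. Fallback, from 3 back to 4: palladium-catalysed hydroxylation (Pd2(dba)3, tBuXPhos, KOH, dioxane–H2O, 100 °C) should give 2,4,6-tris(benzyloxy)benzene-1,3-diol F4. Hydroxide has no β-hydrogen, which closes the reduction channel. The diol is O-methylated without purification (MeI, K2CO3, acetone) to 4.

3. Step 6. The α-methoxy ester enolate may condense with itself or decompose on warming before it has acylated the electron-rich benzoate, and the β-keto ester may revert by retro-Claisen cleavage during work-up. Fallback, from 7 back to 12 (bypassing 10 and step 7): MeNHOMe·HCl and iPrMgCl (THF, −20 °C) should convert the benzyl ester directly into the Weinreb amide 3,5-bis(benzyloxy)-N,4-dimethoxy-N-methylbenzamide F5. Methoxymethyllithium F6, made from Bu3SnCH2OMe and n-BuLi (THF, −78 °C) by tin–lithium exchange, then adds once to the amide, and the chelated tetrahedral adduct collapses on work-up to ketone 12.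

**Further compounds**

F1 | step 8 | [2,4,6-tris(benzyloxy)-3,5-dimethoxyphenyl]magnesium chloride | COc1c(OCc2ccccc2)c([Mg]Cl)c(OCc2ccccc2)c(OC)c1OCc1ccccc1
F2 | step 8 | 2,4,6-tris(benzyloxy)-3,5-dimethoxybenzoic acid | COc1c(OCc2ccccc2)c(C(=O)O)c(OCc2ccccc2)c(OC)c1OCc1ccccc1
F3 | step 8 | 2,4,6-tris(benzyloxy)-3,5-dimethoxybenzoyl chloride | COc1c(OCc2ccccc2)c(C(=O)Cl)c(OCc2ccccc2)c(OC)c1OCc1ccccc1
F4 | step 3 | 2,4,6-tris(benzyloxy)benzene-1,3-diol | Oc1c(OCc2ccccc2)cc(OCc2ccccc2)c(O)c1OCc1ccccc1
F5 | step 6 | 3,5-bis(benzyloxy)-N,4-dimethoxy-N-methylbenzamide | COc1c(OCc2ccccc2)cc(C(=O)N(C)OC)cc1OCc1ccccc1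
F6 | step 6 | methoxymethyllithium | [Li]COC
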